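**Plan**
- Retrosynthetic cuts, in order: side-chain C4'=C5' (cross-metathesis); lactone acyl C–O and C7–C1' (lactonisation, alkenylchromium addition to a C7 aldehyde; C7 is the lactone O–CH carbon, primes denote the side chain); ring A C2=C3 (ring-closing metathesis); C1–C2 (vinyl Grignard on a Weinreb amide); the two exocyclic C–C bonds at C6 (lactone enolate alkylations).
- Forward order: the open C1–C6 chain is built on (S)-5-(hydroxymethyl)-γ-butyrolactone, ring A is closed first, the spiro-lactone ring second, and the side-chain terminus is attached last.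
- Enabling feature: ring A (C1–C6) is a cyclohex-2-enone in which C2=C3 sits between the C1 ketone, anchored on the quaternary spiro carbon C6, and the oxygen-bearing C4; opening that alkene leaves an acryloyl group on C6 and a vinyl group on a C4 silyl ether.
- Stereochemistry: C4 (S) is the carbinol carbon of the chiral-pool lactone; C6 (R) comes from the second lactone alkylation anti to the trityloxymethyl group; C7 (R) from a ligand-controlled alkenylchromium addition; 1'E from syn-carboalumination and 4'E from the cross-metathesis.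

Key step: step 12

Remark: kinetic deprotonation of the mono-alkylated lactone is assumed to occur at the ring α-carbon and not at the tert-butyl ester methylene (a fallback is given); 4-methoxybenzyl chloromethyl ether is made fresh in steps 3 and 4.

**Route**

Step 1
Reactants: 1 (S)-5-(hydroxymethyl)dihydrofuran-2(3H)-one
Product: 2 (5S)-5-[(triphenylmethoxy)methyl]oxolan-2-one
Conditions: TrCl, pyridine, DMAP (cat.), CH2Cl2, rt
Reagents that add atoms: trityl chloride, ClC(c1ccccc1)(c1ccccc1)c1ccccc1
Why: Tritylation of the primary alcohol (SN1-type etherification through the trityl cation) installs the bulky group that later shields one face of the lactone enolates; no stereocenter is touched.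

Step 2
Reactants: 2 (5S)-5-[(triphenylmethoxy)methyl]oxolan-2-one; 3 tert-butyl bromoacetate
Product: 5 tert-butyl 2-[(3S,5S)-2-oxo-5-[(triphenylmethoxy)methyl]oxolan-3-yl]acetate, via lithium lactone enolate 4 (not isolated)
Conditions: LiN(iPr)2, THF, −78 °C; then 3, −78 °C
Reagents that add atoms: none
Why: Enolate alkylation of a γ-lactone, in which the C5 trityloxymethyl group blocks its own face so that the bromoacetate should enter trans to give the (3S,5S) isomer, a center that is made planar again in step 5.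

Step 3
Reactants: 6 4-methoxybenzyl alcohol; 7 chloromethyl methyl sulfide
Product: 9 1-methoxy-4-{[(methylsulfanyl)methoxy]methyl}benzene, via sodium 4-methoxybenzyl oxide 8 (not isolated)
Conditions: NaH, DME, 0 °C; then 7, NaI (cat.), 0 °C → rt
Reagents that add atoms: none
Why: Williamson ether synthesis of the sodium alkoxide with the α-chloro sulfide (iodide catalysis) gives the methylthiomethyl ether.

Step 4
Reactants: 9 1-methoxy-4-{[(methylsulfanyl)methoxy]methyl}benzene
Product: 10 1-[(chloromethoxy)methyl]-4-methoxybenzene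
Conditions: SO2Cl2, CH2Cl2, −78 °C; volatiles removed, used at once
Reagents that add atoms: sulfuryl chloride, O=S(=O)(Cl)Cl
Why: Chlorinative cleavage of the O,S-acetal (S-chlorosulfonium formation, loss of the sulfenyl chloride, chloride capture of the oxocarbenium ion) is the standard entry to alkoxymethyl chlorides.

Step 5
Reactants: 5 tert-butyl 2-[(3S,5S)-2-oxo-5-[(triphenylmethoxy)methyl]oxolan-3-yl]acetate; 10 1-[(chloromethoxy)methyl]-4-methoxybenzene
Product: 12 tert-butyl 2-[(3R,5S)-3-{[(4-methoxyphenyl)methoxy]methyl}-2-oxo-5-[(triphenylmethoxy)methyl]oxolan-3-yl]acetate, via tetrasubstituted lithium enolate 11 (not isolated)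
Conditions: LiN(iPr)2, THF, −78 °C; then 10, −78 → −40 °C
Reagents that add atoms: none
Why: Second lactone enolate alkylation, in which the ring α-C–H (more acidic than the hindered tert-butyl ester CH2) is removed and the reactive α-chloro ether should attack the enolate face anti to the C5 trityloxymethyl group (1,3-induction), setting the quaternary center as 3R with the acetate arm cis to that group.

Step 6
Reactants: 12 tert-butyl 2-[(3R,5S)-3-{[(4-methoxyphenyl)methoxy]methyl}-2-oxo-5-[(triphenylmethoxy)methyl]oxolan-3-yl]acetate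
Product: 13 tert-butyl 2-[(3R,5S)-5-(hydroxymethyl)-3-{[(4-methoxyphenyl)methoxy]methyl}-2-oxooxolan-3-yl]acetate
Conditions: camphorsulfonic acid (cat.), MeOH/CH2Cl2, 0 °C → rt
Reagents that add atoms: none
Why: Acid-catalysed solvolysis of the trityl ether (SN1, trityl cation trapped by methanol) should leave the 4-methoxybenzyl ether, the tert-butyl ester and the γ-lactone untouched.

Step 7
Reactants: 13 tert-butyl 2-[(3R,5S)-5-(hydroxymethyl)-3-{[(4-methoxyphenyl)methoxy]methyl}-2-oxooxolan-3-yl]acetate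
Product: 14 tert-butyl 2-[(3R,5S)-5-formyl-3-{[(4-methoxyphenyl)methoxy]methyl}-2-oxooxolan-3-yl]acetate
Conditions: Dess–Martin periodinane, CH2Cl2, 0 °C → rt; used crude
Reagents that add atoms: none
Why: Dess–Martin oxidation gives the aldehyde under non-basic conditions, which protects the epimerisable α-acyloxy center.

Step 8
Reactants: 14 tert-butyl 2-[(3R,5S)-5-formyl-3-{[(4-methoxyphenyl)methoxy]methyl}-2-oxooxolan-3-yl]acetate
Product: 15 tert-butyl 2-[(3R,5S)-5-ethenyl-3-{[(4-methoxyphenyl)methoxy]methyl}-2-oxooxolan-3-yl]acetate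
Conditions: Ph3PCH3Br, KN(SiMe3)2, THF, 0 °C; then 14, −78 → 0 °C
Reagents that add atoms: methyltriphenylphosphonium bromide, [Br-].C[P+](c1ccccc1)(c1ccccc1)c1ccccc1
Why: Wittig methylenation, in which the non-stabilised ylide adds to the aldehyde far faster than to the hindered lactone and ester carbonyls, and the low temperature limits epimerisation of the α-oxygenated center.

Step 9
Reactants: 15 tert-butyl 2-[(3R,5S)-5-ethenyl-3-{[(4-methoxyphenyl)methoxy]methyl}-2-oxooxolan-3-yl]acetate
Product: 16 tert-butyl (3R,5S)-5-hydroxy-3-{[(4-methoxyphenyl)methoxy]methyl}-3-[methoxy(methyl)carbamoyl]hept-6-enoate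
Conditions: MeNH(OMe)·HCl, AlMe3, CH2Cl2, 0 °C → rt; used crude
Reagents that add atoms: N,O-dimethylhydroxylamine hydrochloride, CNOC.Cl
Why: Weinreb aminolysis of the lactone by the aluminium amide (acyl substitution) opens the ring and frees the C4 hydroxyl, while the tert-butyl ester is too hindered to react.

Step 10
Reactants: 16 tert-butyl (3R,5S)-5-hydroxy-3-{[(4-methoxyphenyl)methoxy]methyl}-3-[methoxy(methyl)carbamoyl]hept-6-enoate
Product: 17 tert-butyl (3R,5S)-5-[(tert-butyldimethylsilyl)oxy]-3-{[(4-methoxyphenyl)methoxy]methyl}-3-[methoxy(methyl)carbamoyl]hept-6-enoate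
Conditions: TBSCl, imidazole, DMF, rt
Reagents that add atoms: tert-butyldimethylsilyl chloride, CC(C)(C)[Si](C)(C)Cl
Why: Imidazole-promoted silylation of the secondary allylic alcohol stops relactonisation and protects the C4 oxygen for the organometallic steps.

Step 11
Reactants: 17 tert-butyl (3R,5S)-5-[(tert-butyldimethylsilyl)oxy]-3-{[(4-methoxyphenyl)methoxy]methyl}-3-[methoxy(methyl)carbamoyl]hept-6-enoate; 18 vinylmagnesium bromide
Product: 19 tert-butyl (3R,5S)-5-[(tert-butyldimethylsilyl)oxy]-3-{[(4-methoxyphenyl)methoxy]methyl}-3-(prop-2-enoyl)hept-6-enoate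
Conditions: CH2=CHMgBr, THF, −20 → 0 °C; poured into cold 1 M HCl
Reagents that add atoms: none
Why: Weinreb ketone synthesis, in which the chelated tetrahedral magnesium adduct stops at single addition, the acidic inverse quench protonates the released amine before it can add to the enone, and the bulky tert-butyl ester is spared.

Step 12
Reactants: 19 tert-butyl (3R,5S)-5-[(tert-butyldimethylsilyl)oxy]-3-{[(4-methoxyphenyl)methoxy]methyl}-3-(prop-2-enoyl)hept-6-enoate
Product: 20 tert-butyl 2-[(1R,5S)-5-[(tert-butyldimethylsilyl)oxy]-1-{[(4-methoxyphenyl)methoxy]methyl}-2-oxocyclohex-3-en-1-yl]acetate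
Conditions: RuCl2(H2IMes)(=CH-C6H4-2-OiPr) (second-generation Hoveyda–Grubbs catalyst, H2IMes = 1,3-dimesitylimidazolidin-2-ylidene; 5 mol %), CH2Cl2 (0.005 M), 40 °C
Reagents that add atoms: none
Why: Ring-closing olefin metathesis: the ruthenium benzylidene exchanges onto the monosubstituted alkene next to the silyl ether, the more electron-rich terminus, and the resulting alkylidene adds across the acryloyl C=C in an intramolecular [2+2] cycloaddition; cycloreversion of the ruthenacyclobutane releases the C2=C3 alkene, and the methylidene left on ruthenium turns over with loss of ethene. The closest known reaction type is the ring-closing metathesis of vinyl ketone/allylic ether dienes to 4-oxygenated cyclohex-2-enones. Ring A closes as a six-membered carbocycle by C2=C3 bond formation, and the ring size allows only the cis alkene. No stereocenter is formed; C4 and C6 are carried unchanged from 19. The step needs chemoselectivity for cyclisation over intermolecular metathesis, which 19 secures by having only these two terminal alkenes, by the quaternary C6 that presses the two arms together (Thorpe–Ingold effect) and by high dilution.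

Step 13
Reactants: 20 tert-butyl 2-[(1R,5S)-5-[(tert-butyldimethylsilyl)oxy]-1-{[(4-methoxyphenyl)methoxy]methyl}-2-oxocyclohex-3-en-1-yl]acetate
Product: 21 tert-butyl 2-[(1R,5S)-5-[(tert-butyldimethylsilyl)oxy]-1-(hydroxymethyl)-2-oxocyclohex-3-en-1-yl]acetate
Conditions: DDQ, CH2Cl2/aqueous pH 7 buffer, 0 °C → rt
Reagents that add atoms: none
Why: Oxidative cleavage of the 4-methoxybenzyl ether (hydride abstraction from the electron-rich benzylic position, hydrolysis of the oxocarbenium ion) should spare the silyl ether, the electron-poor enone and the ester.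

Step 14
Reactants: 21 tert-butyl 2-[(1R,5S)-5-[(tert-butyldimethylsilyl)oxy]-1-(hydroxymethyl)-2-oxocyclohex-3-en-1-yl]acetate
Product: 22 tert-butyl 2-[(1R,5S)-5-[(tert-butyldimethylsilyl)oxy]-1-formyl-2-oxocyclohex-3-en-1-yl]acetate
Conditions: Dess–Martin periodinane, CH2Cl2, 0 °C → rt; used at once
Reagents that add atoms: none
Why: Dess–Martin oxidation under neutral conditions gives the non-enolisable β-keto aldehyde and avoids the base-induced retro-aldol loss of formaldehyde from the β-hydroxy ketone.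

Step 15
Reactants: 23 pent-1-en-4-yne
Product: 25 (1E)-1-iodo-2-methylpenta-1,4-diene, via alkenyldimethylalane 24 (not isolated)
Conditions: AlMe3, Cp2ZrCl2 (cat.), CH2Cl2, 0 °C → rt; then I2, THF, −30 → 0 °C
Reagents that add atoms: trimethylaluminium, C[Al](C)C; iodine, II
Why: Negishi zirconium-catalysed carboalumination adds methyl and aluminium syn across the alkyne with aluminium at the terminus, and iodinolysis with retention gives the E iodide, the monosubstituted alkene being unreactive.

Step 16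
Reactants: 22 tert-butyl 2-[(1R,5S)-5-[(tert-butyldimethylsilyl)oxy]-1-formyl-2-oxocyclohex-3-en-1-yl]acetate; 25 (1E)-1-iodo-2-methylpenta-1,4-diene
Product: 26 tert-butyl 2-[(1R,5S)-5-[(tert-butyldimethylsilyl)oxy]-1-[(1R,2E)-1-hydroxy-3-methylhexa-2,5-dien-1-yl]-2-oxocyclohex-3-en-1-yl]acetate
Conditions: CrCl2, NiCl2 (cat.), N-{2-[(4S)-4-isopropyl-4,5-dihydro-1,3-oxazol-2-yl]-6-methylphenyl}methanesulfonamide (or its 4R antipode), Et3N, THF, rt
Reagents that add atoms: none
Why: Nozaki–Hiyama–Kishi reaction, in which zerovalent nickel inserts into the C–I bond, the alkenyl group passes to trivalent chromium with retention of geometry and adds only to the aldehyde, and the chiral sulfonamide on chromium, used as the antipode that delivers the alkenyl group to the Re face (to be assigned on a trial run by Mosher ester analysis), should set C7 as R.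

Step 17
Reactants: 26 tert-butyl 2-[(1R,5S)-5-[(tert-butyldimethylsilyl)oxy]-1-[(1R,2E)-1-hydroxy-3-methylhexa-2,5-dien-1-yl]-2-oxocyclohex-3-en-1-yl]acetate
Product: 27 (1R,5R,9S)-9-[(tert-butyldimethylsilyl)oxy]-1-[(1E)-2-methylpenta-1,4-dien-1-yl]-2-oxaspiro[4.5]dec-7-ene-3,6-dione
Conditions: camphorsulfonic acid (cat.), CH2Cl2, rt
Reagents that add atoms: none
Why: Acid-catalysed intramolecular transesterification (γ-lactonisation, 5-exo-trig, helped by the quaternary carbon) closes the spiro-lactone without breaking the C7–O bond, so the C7 configuration is kept, and no acid-labile tertiary allylic alcohol is present yet.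

Step 18
Reactants: 27 (1R,5R,9S)-9-[(tert-butyldimethylsilyl)oxy]-1-[(1E)-2-methylpenta-1,4-dien-1-yl]-2-oxaspiro[4.5]dec-7-ene-3,6-dione
Product: 28 (1R,5R,9S)-9-hydroxy-1-[(1E)-2-methylpenta-1,4-dien-1-yl]-2-oxaspiro[4.5]dec-7-ene-3,6-dione
Conditions: HF·pyridine, pyridine, THF, 0 °C → rt
Reagents that add atoms: none
Why: Fluoride-driven desilylation under buffered, non-basic conditions frees the C4 hydroxyl without opening the lactone or isomerising the γ-oxygenated enone.

Step 19
Reactants: 28 (1R,5R,9S)-9-hydroxy-1-[(1E)-2-methylpenta-1,4-dien-1-yl]-2-oxaspiro[4.5]dec-7-ene-3,6-dione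
Product: 29 (1R,5R,9S)-1-[(1E)-2-methylpenta-1,4-dien-1-yl]-3,6-dioxo-2-oxaspiro[4.5]dec-7-en-9-yl acetate
Conditions: Ac2O, pyridine, DMAP (cat.), CH2Cl2, 0 °C
Reagents that add atoms: acetic anhydride, CC(=O)OC(C)=O
Why: DMAP-catalysed acylation of the only hydroxyl, a secondary allylic alcohol, under bases too weak to epimerise C4 through the dienolate.

Step 20
Reactants: 29 (1R,5R,9S)-1-[(1E)-2-methylpenta-1,4-dien-1-yl]-3,6-dioxo-2-oxaspiro[4.5]dec-7-en-9-yl acetate; 30 2-methylbut-3-en-2-ol
Product: 31 (+)-miliusane XVII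
Conditions: 30 (10 equiv), RuCl2(H2IMes)(=CH-C6H4-2-OiPr) (5–10 mol %), 1,4-benzoquinone (cat.), CH2Cl2, 40 °C
Reagents that add atoms: none
Why: Olefin cross-metathesis of the terminal allyl alkene with an excess of the hindered tertiary allylic alcohol, in which the bulky carbinol group in the ruthenacyclobutane should enforce the 4'E geometry while the ring enone and the trisubstituted alkene stay inert and the quinone suppresses hydride-induced migration of the skipped diene.

**Compound list**

1 | (S)-5-(hydroxymethyl)dihydrofuran-2(3H)-one | OC[C@@H]1CCC(=O)O1 | starting material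
2 | (5S)-5-[(triphenylmethoxy)methyl]oxolan-2-one | O(C[C@@H]1CCC(=O)O1)C(c1ccccc1)(c1ccccc1)c1ccccc1 | intermediate
3 | tert-butyl bromoacetate | CC(C)(C)OC(=O)CBr | starting material
4 | lithium (5S)-5-[(triphenylmethoxy)methyl]-4,5-dihydrofuran-2-olate (not isolated) | [Li+].[O-]C1=CC[C@@H](COC(c2ccccc2)(c2ccccc2)c2ccccc2)O1 | intermediate
5 | tert-butyl 2-[(3S,5S)-2-oxo-5-[(triphenylmethoxy)methyl]oxolan-3-yl]acetate (3,5-trans) | O(C[C@@H]1C[C@@H](CC(=O)OC(C)(C)C)C(=O)O1)C(c1ccccc1)(c1ccccc1)c1ccccc1 | intermediate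
6 | 4-methoxybenzyl alcohol | COc1ccc(CO)cc1 | starting material
7 | chloromethyl methyl sulfide | CSCCl | starting material
8 | sodium (4-methoxyphenyl)methanolate (not isolated) | COc1ccc(C[O-])cc1.[Na+] | intermediate
9 | 1-methoxy-4-{[(methylsulfanyl)methoxy]methyl}benzene | COc1ccc(COCSC)cc1 | intermediate
10 | 1-[(chloromethoxy)methyl]-4-methoxybenzene | COc1ccc(COCCl)cc1 | intermediate
11 | lithium (5S)-3-(2-tert-butoxy-2-oxoethyl)-5-[(triphenylmethoxy)methyl]-4,5-dihydrofuran-2-olate (not isolated) | [Li+].[O-]C1=C(CC(=O)OC(C)(C)C)C[C@@H](COC(c2ccccc2)(c2ccccc2)c2ccccc2)O1 | intermediate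
12 | tert-butyl 2-[(3R,5S)-3-{[(4-methoxyphenyl)methoxy]methyl}-2-oxo-5-[(triphenylmethoxy)methyl]oxolan-3-yl]acetate | O(C[C@@H]1C[C@@](CC(=O)OC(C)(C)C)(COCc2ccc(OC)cc2)C(=O)O1)C(c1ccccc1)(c1ccccc1)c1ccccc1 | intermediate
13 | tert-butyl 2-[(3R,5S)-5-(hydroxymethyl)-3-{[(4-methoxyphenyl)methoxy]methyl}-2-oxooxolan-3-yl]acetate | OC[C@@H]1C[C@@](CC(=O)OC(C)(C)C)(COCc2ccc(OC)cc2)C(=O)O1 | intermediate
14 | tert-butyl 2-[(3R,5S)-5-formyl-3-{[(4-methoxyphenyl)methoxy]methyl}-2-oxooxolan-3-yl]acetate | O=C[C@@H]1C[C@@](CC(=O)OC(C)(C)C)(COCc2ccc(OC)cc2)C(=O)O1 | intermediate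
15 | tert-butyl 2-[(3R,5S)-5-ethenyl-3-{[(4-methoxyphenyl)methoxy]methyl}-2-oxooxolan-3-yl]acetate | C=C[C@@H]1C[C@@](CC(=O)OC(C)(C)C)(COCc2ccc(OC)cc2)C(=O)O1 | intermediate
16 | tert-butyl (3R,5S)-5-hydroxy-3-{[(4-methoxyphenyl)methoxy]methyl}-3-[methoxy(methyl)carbamoyl]hept-6-enoate | C=C[C@@H](O)C[C@@](CC(=O)OC(C)(C)C)(COCc1ccc(OC)cc1)C(=O)N(C)OC | intermediate
17 | tert-butyl (3R,5S)-5-[(tert-butyldimethylsilyl)oxy]-3-{[(4-methoxyphenyl)methoxy]methyl}-3-[methoxy(methyl)carbamoyl]hept-6-enoate | C=C[C@@H](O[Si](C)(C)C(C)(C)C)C[C@@](CC(=O)OC(C)(C)C)(COCc1ccc(OC)cc1)C(=O)N(C)OC | intermediate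
18 | vinylmagnesium bromide | C=C[Mg]Br | starting material
19 | tert-butyl (3R,5S)-5-[(tert-butyldimethylsilyl)oxy]-3-{[(4-methoxyphenyl)methoxy]methyl}-3-(prop-2-enoyl)hept-6-enoate | CC(C)(C)[Si](C)(C)O[C@H](C=C)C[C@@](C(=O)C=C)(CC(=O)OC(C)(C)C)COCc1ccc(OC)cc1 | intermediate
20 | tert-butyl 2-[(1R,5S)-5-[(tert-butyldimethylsilyl)oxy]-1-{[(4-methoxyphenyl)methoxy]methyl}-2-oxocyclohex-3-en-1-yl]acetate | CC(C)(C)[Si](C)(C)O[C@@H]1C=CC(=O)[C@@](COCc2ccc(OC)cc2)(CC(=O)OC(C)(C)C)C1 | intermediate
21 | tert-butyl 2-[(1R,5S)-5-[(tert-butyldimethylsilyl)oxy]-1-(hydroxymethyl)-2-oxocyclohex-3-en-1-yl]acetate | CC(C)(C)[Si](C)(C)O[C@@H]1C=CC(=O)[C@@](CO)(CC(=O)OC(C)(C)C)C1 | intermediate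
22 | tert-butyl 2-[(1R,5S)-5-[(tert-butyldimethylsilyl)oxy]-1-formyl-2-oxocyclohex-3-en-1-yl]acetate | CC(C)(C)[Si](C)(C)O[C@@H]1C=CC(=O)[C@@](C=O)(CC(=O)OC(C)(C)C)C1 | intermediate
23 | pent-1-en-4-yne | C=CCC#C | starting material
24 | dimethyl[(1E)-2-methylpenta-1,4-dien-1-yl]alumane (not isolated) | C[Al](C)/C=C(\C)CC=C | intermediate
25 | (1E)-1-iodo-2-methylpenta-1,4-diene | I/C=C(\C)CC=C | intermediate
26 | tert-butyl 2-[(1R,5S)-5-[(tert-butyldimethylsilyl)oxy]-1-[(1R,2E)-1-hydroxy-3-methylhexa-2,5-dien-1-yl]-2-oxocyclohex-3-en-1-yl]acetate | CC(C)(C)[Si](C)(C)O[C@@H]1C=CC(=O)[C@@]([C@H](O)/C=C(\C)CC=C)(CC(=O)OC(C)(C)C)C1 | intermediate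
27 | (1R,5R,9S)-9-[(tert-butyldimethylsilyl)oxy]-1-[(1E)-2-methylpenta-1,4-dien-1-yl]-2-oxaspiro[4.5]dec-7-ene-3,6-dione | CC(C)(C)[Si](C)(C)O[C@@H]1C=CC(=O)[C@@]2(CC(=O)O[C@@H]2/C=C(\C)CC=C)C1 | intermediate
28 | (1R,5R,9S)-9-hydroxy-1-[(1E)-2-methylpenta-1,4-dien-1-yl]-2-oxaspiro[4.5]dec-7-ene-3,6-dione | O[C@@H]1C=CC(=O)[C@@]2(CC(=O)O[C@@H]2/C=C(\C)CC=C)C1 | intermediate
29 | (1R,5R,9S)-1-[(1E)-2-methylpenta-1,4-dien-1-yl]-3,6-dioxo-2-oxaspiro[4.5]dec-7-en-9-yl acetate | CC(=O)O[C@@H]1C=CC(=O)[C@@]2(CC(=O)O[C@@H]2/C=C(\C)CC=C)C1 | intermediate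
30 | 2-methylbut-3-en-2-ol | C=CC(C)(C)O | starting material
31 | (+)-miliusane XVII, (1R,5R,9S)-1-[(1E,4E)-6-hydroxy-2,6-dimethylhepta-1,4-dien-1-yl]-3,6-dioxo-2-oxaspiro[4.5]dec-7-en-9-yl acetate | CC(=O)O[C@@H]1C=CC(=O)[C@@]2(CC(=O)O[C@@H]2/C=C(\C)C/C=C/C(C)(C)O)C1 | target

**Step count and risks**

Total step count: 20. Longest linear sequence: 17 steps (steps 1, 2, 5 to 14 and 16 to 20, from 1 to 31).

Steps most likely to fail:

Step 5. Proton abstraction may occur at the ester methylene instead of the ring α-carbon, which would put the alkoxymethyl group on the arm, and the electrophile may leak to the face syn to the trityloxymethyl group. The fallback removes the second acidic site by carrying the acetate arm as an allyl group. Setting out from 2, LiN(iPr)2 and allyl bromide give the trans lactone (3R,5S)-3-(prop-2-en-1-yl)-5-[(triphenylmethoxy)methyl]oxolan-2-one F1. A second enolisation with LiN(iPr)2 and alkylation with 10 gives the quaternary allyl lactone F2, the alkoxymethyl group again entering anti to the trityloxymethyl group. Lemieux–Johnson cleavage (OsO4 cat., NaIO4, 2,6-lutidine) turns the allyl alkene into the aldehyde F3, Pinnick oxidation (NaClO2, NaH2PO4, 2-methylbut-2-ene) gives the acid F4, and esterification with Boc2O, DMAP and t-BuOH comes back to the route at 12.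

Step 16. Facial selectivity at the neopentyl aldehyde may be poor if the ligand and the substrate bias are mismatched, and the hindered β-keto aldehyde may add slowly. The fallback changes the metal and the source of induction to a ligand-accelerated organozinc addition. Setting out from 25, iodine–lithium exchange (t-BuLi, Et2O, −78 °C) gives the alkenyllithium F5, and ZnBr2 converts it into the alkenylzinc bromide F6. F6 is added to 22 in the presence of (−)-3-exo-morpholinoisoborneol or its enantiomer (with a chelating diamine to suppress the salt-promoted background reaction), which is aldehyde-selective, and the route is rejoined at 26.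

Step 11. Addition to the α-quaternary Weinreb amide may be slow, so that N–O cleavage of the amide or conjugate addition of the released amine to the new enone takes over. The fallback passes through the aldehyde oxidation level. Setting out from 17, i-Bu2AlH (THF, −78 °C) reduces the Weinreb amide to the aldehyde F7. Vinylmagnesium bromide 18 at −78 °C, quenched cold so that the alkoxide does not lactonise onto the tert-butyl ester, gives the allylic alcohol F8 as a mixture of carbinol epimers. Dess–Martin oxidation then comes back to the route at 19.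

**Further compounds**

F1 | step 5 | (3R,5S)-3-(prop-2-en-1-yl)-5-[(triphenylmethoxy)methyl]oxolan-2-one | O(C[C@@H]1C[C@@H](CC=C)C(=O)O1)C(c1ccccc1)(c1ccccc1)c1ccccc1
F2 | step 5 | (3S,5S)-3-{[(4-methoxyphenyl)methoxy]methyl}-3-(prop-2-en-1-yl)-5-[(triphenylmethoxy)methyl]oxolan-2-one | O(C[C@@H]1C[C@@](CC=C)(COCc2ccc(OC)cc2)C(=O)O1)C(c1ccccc1)(c1ccccc1)c1ccccc1
F3 | step 5 | 2-[(3R,5S)-3-{[(4-methoxyphenyl)methoxy]methyl}-2-oxo-5-[(triphenylmethoxy)methyl]oxolan-3-yl]acetaldehyde | O(C[C@@H]1C[C@@](CC=O)(COCc2ccc(OC)cc2)C(=O)O1)C(c1ccccc1)(c1ccccc1)c1ccccc1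
F4 | step 5 | 2-[(3R,5S)-3-{[(4-methoxyphenyl)methoxy]methyl}-2-oxo-5-[(triphenylmethoxy)methyl]oxolan-3-yl]acetic acid | O(C[C@@H]1C[C@@](CC(=O)O)(COCc2ccc(OC)cc2)C(=O)O1)C(c1ccccc1)(c1ccccc1)c1ccccc1
F5 | step 16 | [(1E)-2-methylpenta-1,4-dien-1-yl]lithium | [Li]/C=C(\C)CC=C
F6 | step 16 | bromo[(1E)-2-methylpenta-1,4-dien-1-yl]zinc | Br[Zn]/C=C(\C)CC=C
F7 | step 11 | tert-butyl (3R,5S)-5-[(tert-butyldimethylsilyl)oxy]-3-formyl-3-{[(4-methoxyphenyl)methoxy]methyl}hept-6-enoate | C=C[C@@H](O[Si](C)(C)C(C)(C)C)C[C@@](CC(=O)OC(C)(C)C)(COCc1ccc(OC)cc1)C=O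
F8 | step 11 | tert-butyl (3R,5S)-5-[(tert-butyldimethylsilyl)oxy]-3-(1-hydroxyprop-2-en-1-yl)-3-{[(4-methoxyphenyl)methoxy]methyl}hept-6-enoate (both carbinol epimers) | C=C[C@@H](O[Si](C)(C)C(C)(C)C)C[C@@](CC(=O)OC(C)(C)C)(COCc1ccc(OC)cc1)C(O)C=C
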